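The runs were computed on assumed constants; scatter was added.

Watch one ratio: c(substrate) at the start over c(substrate) at the reading. Its natural logarithm, divided by the time, tells how fast the flask runs.

| flask | substrate | acid | remark | time |
|---|---|---|---|---|
| noon | 0.20 M | 0.020 M | the very flask that is asked about, followed so far |  |
| dawn | 0.10 M | 0.020 M | run made earlier |  |
| flask | 0.20 M | 0.0200 M |  | 10 h |

- noon (time / h: substrate / %, target / %): 0.500: 95.3, 3.0; 1.33: 90.5, 6.8; 2.50: 84.2, 12.4; 4.00: 78.7, 20.6
- dawn (time / h: substrate / %, target / %): 2.00: 88.1, 12.9; 4.00: 78.0, 20.1; 5.00: 74.6, 24.6; 8.00: 62.2, 36.1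

(each reading ± 1 percentage point)

- part of the substrate that has reacted at 10 h
- pH of the solution at 10 h

- acid is the free proton; pH is minus the decimal logarithm of its molar concentration

1. Open the ledger on substrate, the limiting reagent, at the last dawn reading, 8.00 h: 62.2 % left, 36.1 % in target, 1.7 percentage points unbooked, against a scatter of 1 point on each reading.
2. Read the dawn loss constant from the same reading: 0.0594 h⁻¹, the logarithm of the ratio per hour. At fixed acid this is a pseudo-first-order constant.
3. Check it on the noon run, which holds twice the dawn substrate and the same acid: its reading at 4.00 h gives 0.0599 h⁻¹.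
4. Note that noon target at 4.00 h stands at twice the acid charge while noon substrate keeps to that constant, so book acid as a catalyst, unchanged.
5. Carry the constant to the flask: my reckoning gives 44.8 % reacted at 10 h, with the pH of the acid charge.
6. Set this beside the forecast: 45.5 % and pH 1.7, on the ground that “the reaction is first order in substrate at fixed acid”. Its conversion stands 0.70 points above mine; the pH is the same.

The flask gives 46.1 % reacted and pH 1.70. Its books at 10.0 h read 53.9 % substrate, 41.9 % target and 4.15 % side product.

    substrate + acid → weak acid + acid + target (k = 2.80 L mol⁻¹ h⁻¹)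
    substrate → weak acid + target (k = 0.00270 h⁻¹)
    substrate + target → side product (k = 0.0650 L mol⁻¹ h⁻¹)
    weak acid → by-product carried off (k = 0.560 h⁻¹)
    target → over-reaction product (k = 1.70 × 10⁻⁴ h⁻¹)
    weak acid ⇌ conjugate base + acid, settled at all times (K = 1.30 × 10⁻⁶ M)

The same logarithm on this result gives the flask an average constant of 0.0617 h⁻¹ up to 10 h, beside the dawn reading of 0.0594 h⁻¹. Now reckon the neighbour, the same flask read at 25 h: the dawn constant puts 77.3 % reacted. The neighbour gives 80.0 %, more than that reckoning, and its average constant up to 25 h is 0.0644 h⁻¹. Watch the side product there: the neighbour's books read 20 % substrate, 68.3 % target and 11.5 % side product.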